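**Plan**

1. Retrosynthesis: the five benzyl ethers come off last. The O1–C2 ether bond of ring C is traced back to a 3,4-trans-3,4-diaryl-3,4-dihydrocoumarin, and that lactone is opened by cutting O1–C2 and C2–C3, so that C2 leaves as carbon monoxide.
2. This is possible because C2 of ring C is an unsubstituted carbon held only by O1 and C3, while C3 and C4 each carry one aryl group and one hydrogen. The precursor is therefore a triarylethylene (C3=C4) whose ring A carries the O1 phenol ortho to C4.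
3. The alkene is cut at the bond from C4 to C6 of the flavanone (Suzuki–Miyaura coupling of a deoxybenzoin enol triflate with a naringenin 6-boronate). The deoxybenzoin is cut at C3–ring B (ketone α-arylation of a ring A acetophenone with a ring B bromide).
4. Forward: rings A and B and the flavanone enter ready-made and are joined by the α-arylation and the Suzuki coupling. Ring C closes first as the lactone in the carbonylation and, after reduction, again as the cyclic ether.
5. Stereochemistry: the flavanone C2 comes from (2S)-naringenin and is preserved by avoiding soluble bases. C4 is set by the chiral ligand in the carbonylation, and C3 follows as the 3,4-trans isomer (syn addition to the Z alkene, which is also the thermodynamic outcome).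

Key step: step 12

Remark: the ring A building block 1-[4-(benzyloxy)-2-hydroxyphenyl]ethan-1-one is assumed to be purchasable (otherwise it is one selective benzylation from 2,4-dihydroxyacetophenone).
Remark: the carbinol centre that appears at the flavanone C4 after the hydride reduction is written as the expected 2,4-cis epimer; either epimer serves, because the later oxidation removes this centre.

**Route**

Step 1
Reactants: 1 2,6-dimethoxyphenol
Product: 2 2-(benzyloxy)-1,3-dimethoxybenzene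
Conditions: BnBr, K2CO3, DMF, 60 °C
Reagents that add atoms: benzyl bromide, BrCc1ccccc1
Why: Williamson etherification of the acidic, doubly flanked phenol with a reactive benzylic halide should proceed cleanly.

Step 2
Reactants: 2 2-(benzyloxy)-1,3-dimethoxybenzene
Product: 3 3-(benzyloxy)-1-bromo-2,4-dimethoxybenzene
Conditions: NBS, MeCN, 0 °C to rt
Reagents that add atoms: N-bromosuccinimide, O=C1CCC(=O)N1Br
Why: Electrophilic aromatic bromination of a 1,2,3-trioxygenated benzene goes para to one outer methoxy group and ortho to the other, as with 1,2,3-trimethoxybenzene, which gives the substitution pattern of ring B.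

Step 3
Reactants: 4 1-[4-(benzyloxy)-2-hydroxyphenyl]ethan-1-one
Product: 5 1-[4-(benzyloxy)-2-(methoxymethoxy)phenyl]ethan-1-one
Conditions: MOMCl, K2CO3, acetone, reflux
Reagents that add atoms: chloromethyl methyl ether, COCCl
Why: Williamson-type alkylation with the reactive α-chloro ether protects the hydrogen-bonded ortho phenol as a MOM acetal that tolerates the strong bases of steps 4 and 5.

Step 4
Reactants: 5 1-[4-(benzyloxy)-2-(methoxymethoxy)phenyl]ethan-1-one; 3 3-(benzyloxy)-1-bromo-2,4-dimethoxybenzene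
Product: 6 1-[4-(benzyloxy)-2-(methoxymethoxy)phenyl]-2-[3-(benzyloxy)-2,4-dimethoxyphenyl]ethan-1-one
Conditions: Pd2(dba)3, Xantphos, NaOtBu, THF, 70 °C
Reagents that add atoms: none
Why: Palladium-catalysed α-arylation of a methyl ketone (Buchwald–Hartwig type) joins ring B to the future C3 and should stop at monoarylation because the product rests as its stabilised enolate.

Step 5
Reactants: 6 1-[4-(benzyloxy)-2-(methoxymethoxy)phenyl]-2-[3-(benzyloxy)-2,4-dimethoxyphenyl]ethan-1-one
Product: 8 (Z)-1-[4-(benzyloxy)-2-(methoxymethoxy)phenyl]-2-[3-(benzyloxy)-2,4-dimethoxyphenyl]vinyl trifluoromethanesulfonate, via potassium Z-enolate 7 (not isolated)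
Conditions: KN(SiMe3)2, THF, −78 °C; then PhNTf2, −78 °C to 0 °C
Reagents that add atoms: N-phenylbis(trifluoromethanesulfonimide), O=S(=O)(N(c1ccccc1)S(=O)(=O)C(F)(F)F)C(F)(F)F
Why: Enolate O-sulfonylation: deprotonation of the aryl benzyl ketone gives the Z enolate (oxygen cis to ring B, the two aryl groups trans), and this geometry is carried into the enol triflate.

Step 6
Reactants: 9 (2S)-naringenin
Product: 10 (2S)-7-(benzyloxy)-2-[4-(benzyloxy)phenyl]-5-hydroxychroman-4-one
Conditions: BnOH, PPh3, DIAD, THF, 0 °C to rt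
Reagents that add atoms: benzyl alcohol, OCc1ccccc1
Why: Mitsunobu etherification alkylates the two free, acidic phenols (7-OH and 4'-OH) and leaves the hydrogen-bonded 5-OH, and the absence of a free base keeps the flavanone heterocycle closed so that C2 retains its configuration.

Step 7
Reactants: 10 (2S)-7-(benzyloxy)-2-[4-(benzyloxy)phenyl]-5-hydroxychroman-4-one
Product: 11 (2S)-7-(benzyloxy)-2-[4-(benzyloxy)phenyl]-5-hydroxy-6-iodochroman-4-one
Conditions: BnMe3N·ICl2, CaCO3, CH2Cl2–MeOH, rt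
Reagents that add atoms: benzyltrimethylammonium dichloroiodate, C[N+](C)(C)Cc1ccccc1.Cl[I-]Cl
Why: Electrophilic aromatic iodination of the phloroglucinol ring should take place ortho to the free, hydrogen-bonded 5-OH, that is at C6, as is known for 5-hydroxy-7-alkoxy flavonoids with this reagent, while CaCO3 takes up the HCl.

Step 8
Reactants: 11 (2S)-7-(benzyloxy)-2-[4-(benzyloxy)phenyl]-5-hydroxy-6-iodochroman-4-one
Product: 12 (2S)-5,7-bis(benzyloxy)-2-[4-(benzyloxy)phenyl]-6-iodochroman-4-one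
Conditions: BnBr, Ag2O, CH2Cl2, rt, dark
Reagents that add atoms: benzyl bromide, BrCc1ccccc1
Why: Silver oxide-promoted Williamson etherification (Purdie conditions) benzylates the chelated 5-OH because Ag2O activates the bromide and takes up HBr without a soluble base, so the retro-oxa-Michael ring opening that would racemise C2 is avoided.

Step 9
Reactants: 12 (2S)-5,7-bis(benzyloxy)-2-[4-(benzyloxy)phenyl]-6-iodochroman-4-one
Product: 13 (2S)-5,7-bis(benzyloxy)-2-[4-(benzyloxy)phenyl]-6-(4,4,5,5-tetramethyl-1,3,2-dioxaborolan-2-yl)chroman-4-one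
Conditions: B2pin2, Pd(OAc)2, SPhos, KOAc, 1,4-dioxane, 80 °C
Reagents that add atoms: bis(pinacolato)diboron, CC1(C)OB(OC1(C)C)B1OC(C)(C)C(C)(C)O1
Why: Miyaura borylation of the aryl iodide, with the bulky electron-rich biarylphosphine to carry the di-ortho-substituted carbon through oxidative addition and transmetalation and with acetate as a base too weak to enolise the flavanone.

Step 10
Reactants: 8 (Z)-enol triflate of the deoxybenzoin; 13 naringenin 6-boronate
Product: 14 (2S)-5,7-bis(benzyloxy)-2-[4-(benzyloxy)phenyl]-6-[(Z)-1-[4-(benzyloxy)-2-(methoxymethoxy)phenyl]-2-[3-(benzyloxy)-2,4-dimethoxyphenyl]vinyl]chroman-4-one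
Conditions: Pd(OAc)2, SPhos, K3PO4, THF–H2O, 40 °C
Reagents that add atoms: none
Why: Suzuki–Miyaura coupling of an alkenyl triflate proceeds with retention of the alkene geometry, so the flavanone ends up cis to ring B, and SPhos is suited to 2,6-dialkoxyaryl boron partners at low temperature.

Step 11
Reactants: 14 MOM-protected triarylethylene
Product: 15 (2S)-5,7-bis(benzyloxy)-2-[4-(benzyloxy)phenyl]-6-[(Z)-1-[4-(benzyloxy)-2-hydroxyphenyl]-2-[3-(benzyloxy)-2,4-dimethoxyphenyl]vinyl]chroman-4-one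
Conditions: HCl (aq.), MeOH–THF, 40 °C
Reagents that add atoms: none
Why: Acid-catalysed acetal cleavage should free only the ring A phenol, since benzyl ethers, the flavanone and the trisubstituted alkene are stable to dilute acid.

Step 12
Reactants: 15 ortho-hydroxy triarylethylene
Product: 16 (3R,4S)-7-(benzyloxy)-3-[3-(benzyloxy)-2,4-dimethoxyphenyl]-4-[(2S)-5,7-bis(benzyloxy)-2-[4-(benzyloxy)phenyl]-4-oxochroman-6-yl]chroman-2-one (3,4-trans lactone)
Conditions: Pd(OAc)2, (R,R)-DIOP, TsOH, CO (40 bar), toluene, 100 °C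
Reagents that add atoms: carbon monoxide, [C-]#[O+]
Why: Proposed new method: a palladium hydride generated from Pd(OAc)2, the bisphosphine and TsOH under CO should add across C3=C4 of 15, hydrogen to the diaryl carbon C4 and palladium to the benzylic C3; CO then inserts into the C3–Pd bond (C2–C3) and the ortho phenol of ring A attacks the acylpalladium (O1–C2), which releases the lactone and returns the hydride. The closest known reaction type is the palladium-catalysed asymmetric cyclocarbonylation (intramolecular hydroesterification) of 2-vinylphenols and 2-allylphenols to benzo-fused lactones, shown on 1,1-disubstituted alkenes but not on triarylethylenes. Ring C closes as a six-membered lactone by 6-exo-trig attack of the phenol oxygen on the acyl carbon. C4 is set by the ligand, which decides the face of hydride delivery (the antipode of DIOP that leads to 4S has to be established in the first runs, and (R,R) is written provisionally), and C3 is set by the substrate, since syn addition to the Z alkene followed by CO insertion with retention gives the 3,4-trans lactone directly and the enolisable C3–H would in any case equilibrate to trans. The step needs palladium at C3 and not at C4 and ring closure onto ring A only: the fully substituted, doubly arylated C4 blocks palladation there, and both flavanone oxygens next to the linking carbon are benzylated, so the ring A hydroxyl is the only nucleophile within reach.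

Step 13
Reactants: 16 3,4-trans lactone
Product: 17 (2R,3S)-2-[3-(benzyloxy)-2,4-dimethoxyphenyl]-3-[4-(benzyloxy)-2-hydroxyphenyl]-3-[(2S,4S)-5,7-bis(benzyloxy)-2-[4-(benzyloxy)phenyl]-4-hydroxychroman-6-yl]propan-1-ol
Conditions: LiBH4, THF, 0 °C to rt
Reagents that add atoms: none
Why: Hydride reduction with LiBH4 opens the aryl ester to the ring A phenol and the primary alcohol at C2 and also reduces the flavanone carbonyl (mainly to the 2,4-cis alcohol), which is accepted because step 15 restores it, while C3 and C4 are not affected since trans is the stable arrangement at the enolisable C3.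

Step 14
Reactants: 17 phenol diol
Product: 18 (2S,4S)-5,7-bis(benzyloxy)-2-[4-(benzyloxy)phenyl]-6-[(3R,4S)-7-(benzyloxy)-3-[3-(benzyloxy)-2,4-dimethoxyphenyl]chroman-4-yl]chroman-4-ol
Conditions: PPh3, DIAD, THF, 0 °C
Reagents that add atoms: none
Why: Intramolecular Mitsunobu etherification, in which the primary alcohol is activated far faster than the hindered secondary one and is displaced by the ring A phenol (6-exo-tet), closes ring C as the chroman without touching a stereocentre.

Step 15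
Reactants: 18 isoflavan with flavan-4-ol
Product: 19 (2S)-5,7-bis(benzyloxy)-2-[4-(benzyloxy)phenyl]-6-[(3R,4S)-7-(benzyloxy)-3-[3-(benzyloxy)-2,4-dimethoxyphenyl]chroman-4-yl]chroman-4-one
Conditions: DMP, pyridine, CH2Cl2, 0 °C to rt
Reagents that add atoms: none
Why: Dess–Martin oxidation returns the only free hydroxyl group, the benzylic flavan-4-ol, to the flavanone ketone under buffered, non-basic conditions that leave C2 untouched.

Step 16
Reactants: 19 penta-O-benzyl ether of the target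
Product: 20 (2S)-5,7-dihydroxy-6-[(3R,4S)-7-hydroxy-3-(3-hydroxy-2,4-dimethoxyphenyl)chroman-4-yl]-2-(4-hydroxyphenyl)chroman-4-one (CNP0267463.1)
Conditions: H2 (1 atm), Pd/C, EtOAc–MeOH, rt
Reagents that add atoms: none
Why: Catalytic hydrogenolysis should remove all five benzyl ethers in one operation, whereas the methyl ethers, the electron-rich aryl ketone and the C–H stereocentres are inert under these conditions.

**Compound list**

1 | 2,6-dimethoxyphenol | COc1cccc(OC)c1O | starting material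
2 | 2-(benzyloxy)-1,3-dimethoxybenzene | COc1cccc(OC)c1OCc1ccccc1 | intermediate
3 | 3-(benzyloxy)-1-bromo-2,4-dimethoxybenzene | COc1ccc(Br)c(OC)c1OCc1ccccc1 | intermediate
4 | 1-[4-(benzyloxy)-2-hydroxyphenyl]ethan-1-one | CC(=O)c1ccc(OCc2ccccc2)cc1O | starting material
5 | 1-[4-(benzyloxy)-2-(methoxymethoxy)phenyl]ethan-1-one | COCOc1cc(OCc2ccccc2)ccc1C(C)=O | intermediate
6 | 1-[4-(benzyloxy)-2-(methoxymethoxy)phenyl]-2-[3-(benzyloxy)-2,4-dimethoxyphenyl]ethan-1-one | COCOc1cc(OCc2ccccc2)ccc1C(=O)Cc1ccc(OC)c(OCc2ccccc2)c1OC | intermediate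
7 | potassium (Z)-1-[4-(benzyloxy)-2-(methoxymethoxy)phenyl]-2-[3-(benzyloxy)-2,4-dimethoxyphenyl]ethen-1-olate (not isolated) | COCOc1cc(OCc2ccccc2)ccc1/C([O-])=C/c1ccc(OC)c(OCc2ccccc2)c1OC.[K+] | intermediate
8 | (Z)-1-[4-(benzyloxy)-2-(methoxymethoxy)phenyl]-2-[3-(benzyloxy)-2,4-dimethoxyphenyl]vinyl trifluoromethanesulfonate | COCOc1cc(OCc2ccccc2)ccc1/C(OS(=O)(=O)C(F)(F)F)=C/c1ccc(OC)c(OCc2ccccc2)c1OC | intermediate
9 | (2S)-naringenin | O=C1C[C@@H](c2ccc(O)cc2)Oc2cc(O)cc(O)c12 | starting material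
10 | (2S)-7-(benzyloxy)-2-[4-(benzyloxy)phenyl]-5-hydroxychroman-4-one | O=C1C[C@@H](c2ccc(OCc3ccccc3)cc2)Oc2cc(OCc3ccccc3)cc(O)c12 | intermediate
11 | (2S)-7-(benzyloxy)-2-[4-(benzyloxy)phenyl]-5-hydroxy-6-iodochroman-4-one | O=C1C[C@@H](c2ccc(OCc3ccccc3)cc2)Oc2cc(OCc3ccccc3)c(I)c(O)c12 | intermediate
12 | (2S)-5,7-bis(benzyloxy)-2-[4-(benzyloxy)phenyl]-6-iodochroman-4-one | O=C1C[C@@H](c2ccc(OCc3ccccc3)cc2)Oc2cc(OCc3ccccc3)c(I)c(OCc3ccccc3)c12 | intermediate
13 | (2S)-5,7-bis(benzyloxy)-2-[4-(benzyloxy)phenyl]-6-(4,4,5,5-tetramethyl-1,3,2-dioxaborolan-2-yl)chroman-4-one | O=C1C[C@@H](c2ccc(OCc3ccccc3)cc2)Oc2cc(OCc3ccccc3)c(B3OC(C)(C)C(C)(C)O3)c(OCc3ccccc3)c12 | intermediate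
14 | (2S)-5,7-bis(benzyloxy)-2-[4-(benzyloxy)phenyl]-6-[(Z)-1-[4-(benzyloxy)-2-(methoxymethoxy)phenyl]-2-[3-(benzyloxy)-2,4-dimethoxyphenyl]vinyl]chroman-4-one | COCOc1cc(OCc2ccccc2)ccc1/C(c1c(OCc2ccccc2)cc2c(c1OCc1ccccc1)C(=O)C[C@@H](c1ccc(OCc3ccccc3)cc1)O2)=C/c1ccc(OC)c(OCc2ccccc2)c1OC | intermediate
15 | (2S)-5,7-bis(benzyloxy)-2-[4-(benzyloxy)phenyl]-6-[(Z)-1-[4-(benzyloxy)-2-hydroxyphenyl]-2-[3-(benzyloxy)-2,4-dimethoxyphenyl]vinyl]chroman-4-one | Oc1cc(OCc2ccccc2)ccc1/C(c1c(OCc2ccccc2)cc2c(c1OCc1ccccc1)C(=O)C[C@@H](c1ccc(OCc3ccccc3)cc1)O2)=C/c1ccc(OC)c(OCc2ccccc2)c1OC | intermediate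
16 | (3R,4S)-7-(benzyloxy)-3-[3-(benzyloxy)-2,4-dimethoxyphenyl]-4-[(2S)-5,7-bis(benzyloxy)-2-[4-(benzyloxy)phenyl]-4-oxochroman-6-yl]chroman-2-one | COc1ccc([C@@H]2C(=O)Oc3cc(OCc4ccccc4)ccc3[C@H]2c2c(OCc3ccccc3)cc3c(c2OCc2ccccc2)C(=O)C[C@@H](c2ccc(OCc4ccccc4)cc2)O3)c(OC)c1OCc1ccccc1 | intermediate
17 | (2R,3S)-2-[3-(benzyloxy)-2,4-dimethoxyphenyl]-3-[4-(benzyloxy)-2-hydroxyphenyl]-3-[(2S,4S)-5,7-bis(benzyloxy)-2-[4-(benzyloxy)phenyl]-4-hydroxychroman-6-yl]propan-1-ol | COc1ccc([C@H](CO)[C@@H](c2ccc(OCc3ccccc3)cc2O)c2c(OCc3ccccc3)cc3c(c2OCc2ccccc2)[C@@H](O)C[C@@H](c2ccc(OCc4ccccc4)cc2)O3)c(OC)c1OCc1ccccc1 | intermediate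
18 | (2S,4S)-5,7-bis(benzyloxy)-2-[4-(benzyloxy)phenyl]-6-[(3R,4S)-7-(benzyloxy)-3-[3-(benzyloxy)-2,4-dimethoxyphenyl]chroman-4-yl]chroman-4-ol | COc1ccc([C@@H]2COc3cc(OCc4ccccc4)ccc3[C@H]2c2c(OCc3ccccc3)cc3c(c2OCc2ccccc2)[C@@H](O)C[C@@H](c2ccc(OCc4ccccc4)cc2)O3)c(OC)c1OCc1ccccc1 | intermediate
19 | (2S)-5,7-bis(benzyloxy)-2-[4-(benzyloxy)phenyl]-6-[(3R,4S)-7-(benzyloxy)-3-[3-(benzyloxy)-2,4-dimethoxyphenyl]chroman-4-yl]chroman-4-one | COc1ccc([C@@H]2COc3cc(OCc4ccccc4)ccc3[C@H]2c2c(OCc3ccccc3)cc3c(c2OCc2ccccc2)C(=O)C[C@@H](c2ccc(OCc4ccccc4)cc2)O3)c(OC)c1OCc1ccccc1 | intermediate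
20 | (2S)-5,7-dihydroxy-6-[(3R,4S)-7-hydroxy-3-(3-hydroxy-2,4-dimethoxyphenyl)chroman-4-yl]-2-(4-hydroxyphenyl)chroman-4-one (CNP0267463.1) | COc1ccc([C@@H]2COc3cc(O)ccc3[C@H]2c2c(O)cc3c(c2O)C(=O)C[C@@H](c2ccc(O)cc2)O3)c(OC)c1O | target

**Step count and risks**

Total step count: 16. Longest linear sequence: 11 steps (steps 1, 2, 4, 5, 10–16; the naringenin branch, steps 6–9 and 10–16, is equally long).

Steps most likely to fail:

Step 12. The palladium hydride may fail to add to the crowded triaryl alkene, the acid may instead induce hydroalkoxylation of the alkene by the ring A phenol to a dihydrobenzofuran, or hydride delivery may show poor facial selectivity. The fallback sets out from 6, brings C2 in as a carbonate and forms the bond from C4 to the flavanone afterwards, all by known reactions. Acidic methanolysis of the MOM ether of 6 gives 1-[4-(benzyloxy)-2-hydroxyphenyl]-2-[3-(benzyloxy)-2,4-dimethoxyphenyl]ethan-1-one F1. C-acylation and lactonisation with diethyl carbonate and NaH (the classical route from 2-hydroxydeoxybenzoins) gives 7-(benzyloxy)-3-[3-(benzyloxy)-2,4-dimethoxyphenyl]-4-hydroxy-2H-chromen-2-one F2, and Tf2O with Et3N gives its 4-triflate F3. Suzuki–Miyaura coupling of the triflate with boronate 13 (Pd(OAc)2, SPhos, K3PO4) gives the 3,4-diarylcoumarin F4. Hydrogenation over Pd/C poisoned with ethylenediamine, which spares benzyl ethers, should add hydrogen cis to C3=C4 from either face and give the (3S,4S)-cis lactone F5 and the (3R,4R)-cis lactone F6. DBU in the same flask epimerises C3, turning the first into 16 and the second into the (3S,4R)-trans lactone F7, which is removed by chromatography (the two are diastereomers because of the flavanone centre). The route is rejoined at 16; the price is that C4 is no longer controlled.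

Step 10. Transmetalation of the di-ortho-alkoxy aryl boronate may be slow, with competing protodeboronation, and the basic medium may open the flavanone heterocycle with erosion at C2. The fallback sets out from 8 and reverses the polarity of the coupling. Miyaura borylation of 8 (B2pin2, PdCl2(PPh3)2, PPh3, KOPh, toluene, 50 °C) gives 2-[(E)-1-[4-(benzyloxy)-2-(methoxymethoxy)phenyl]-2-[3-(benzyloxy)-2,4-dimethoxyphenyl]vinyl]-4,4,5,5-tetramethyl-1,3,2-dioxaborolane F8, a robust boron partner. It is coupled with iodide 12 (Pd(OAc)2, SPhos, K3PO4) to rejoin the route at 14, which also makes step 9 unnecessary.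

Step 8. Alkylation of the hydrogen-bonded, iodine-flanked 5-OH may be sluggish, and forcing it invites retro-oxa-Michael ring opening and racemisation at C2. The fallback sets out from 11 and takes a redox detour. NaBH4 reduces the carbonyl to (2S,4S)-7-(benzyloxy)-2-[4-(benzyloxy)phenyl]-6-iodochromane-4,5-diol F9, in which the phenol is no longer hydrogen-bonded and ring opening is impossible. BnBr with K2CO3 at rt then benzylates only the phenol to give (2S,4S)-5,7-bis(benzyloxy)-2-[4-(benzyloxy)phenyl]-6-iodochroman-4-ol F10, and Dess–Martin oxidation rejoins the route at 12.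

**Further compounds**

F1 | step 12 | 1-[4-(benzyloxy)-2-hydroxyphenyl]-2-[3-(benzyloxy)-2,4-dimethoxyphenyl]ethan-1-one | COc1ccc(CC(=O)c2ccc(OCc3ccccc3)cc2O)c(OC)c1OCc1ccccc1
F2 | step 12 | 7-(benzyloxy)-3-[3-(benzyloxy)-2,4-dimethoxyphenyl]-4-hydroxy-2H-chromen-2-one | COc1ccc(C2=C(O)c3ccc(OCc4ccccc4)cc3OC2=O)c(OC)c1OCc1ccccc1
F3 | step 12 | 7-(benzyloxy)-3-[3-(benzyloxy)-2,4-dimethoxyphenyl]-2-oxo-2H-chromen-4-yl trifluoromethanesulfonate | COc1ccc(C2=C(OS(=O)(=O)C(F)(F)F)c3ccc(OCc4ccccc4)cc3OC2=O)c(OC)c1OCc1ccccc1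
F4 | step 12 | (2S)-5,7-bis(benzyloxy)-2-[4-(benzyloxy)phenyl]-6-[7-(benzyloxy)-3-[3-(benzyloxy)-2,4-dimethoxyphenyl]-2-oxo-2H-chromen-4-yl]chroman-4-one | COc1ccc(C2=C(c3c(OCc4ccccc4)cc4c(c3OCc3ccccc3)C(=O)C[C@@H](c3ccc(OCc5ccccc5)cc3)O4)c3ccc(OCc4ccccc4)cc3OC2=O)c(OC)c1OCc1ccccc1
F5 | step 12 | (3S,4S)-7-(benzyloxy)-3-[3-(benzyloxy)-2,4-dimethoxyphenyl]-4-[(2S)-5,7-bis(benzyloxy)-2-[4-(benzyloxy)phenyl]-4-oxochroman-6-yl]chroman-2-one (3,4-cis) | COc1ccc([C@H]2C(=O)Oc3cc(OCc4ccccc4)ccc3[C@H]2c2c(OCc3ccccc3)cc3c(c2OCc2ccccc2)C(=O)C[C@@H](c2ccc(OCc4ccccc4)cc2)O3)c(OC)c1OCc1ccccc1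
F6 | step 12 | (3R,4R)-7-(benzyloxy)-3-[3-(benzyloxy)-2,4-dimethoxyphenyl]-4-[(2S)-5,7-bis(benzyloxy)-2-[4-(benzyloxy)phenyl]-4-oxochroman-6-yl]chroman-2-one (3,4-cis) | COc1ccc([C@@H]2C(=O)Oc3cc(OCc4ccccc4)ccc3[C@@H]2c2c(OCc3ccccc3)cc3c(c2OCc2ccccc2)C(=O)C[C@@H](c2ccc(OCc4ccccc4)cc2)O3)c(OC)c1OCc1ccccc1
F7 | step 12 | (3S,4R)-7-(benzyloxy)-3-[3-(benzyloxy)-2,4-dimethoxyphenyl]-4-[(2S)-5,7-bis(benzyloxy)-2-[4-(benzyloxy)phenyl]-4-oxochroman-6-yl]chroman-2-one (3,4-trans) | COc1ccc([C@H]2C(=O)Oc3cc(OCc4ccccc4)ccc3[C@@H]2c2c(OCc3ccccc3)cc3c(c2OCc2ccccc2)C(=O)C[C@@H](c2ccc(OCc4ccccc4)cc2)O3)c(OC)c1OCc1ccccc1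
F8 | step 10 | 2-[(E)-1-[4-(benzyloxy)-2-(methoxymethoxy)phenyl]-2-[3-(benzyloxy)-2,4-dimethoxyphenyl]vinyl]-4,4,5,5-tetramethyl-1,3,2-dioxaborolane | COCOc1cc(OCc2ccccc2)ccc1/C(B1OC(C)(C)C(C)(C)O1)=C/c1ccc(OC)c(OCc2ccccc2)c1OC
F9 | step 8 | (2S,4S)-7-(benzyloxy)-2-[4-(benzyloxy)phenyl]-6-iodochromane-4,5-diol | O[C@H]1C[C@@H](c2ccc(OCc3ccccc3)cc2)Oc2cc(OCc3ccccc3)c(I)c(O)c12
F10 | step 8 | (2S,4S)-5,7-bis(benzyloxy)-2-[4-(benzyloxy)phenyl]-6-iodochroman-4-ol | O[C@H]1C[C@@H](c2ccc(OCc3ccccc3)cc2)Oc2cc(OCc3ccccc3)c(I)c(OCc3ccccc3)c12
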